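The chain length is monomer in chains per chain begun, and you have to choose which initiator charge gives the longer chains in the next run.

- Wednesday's: free monomer 2.6 M; initiator 23 mM; time 40 s
- Thursday's: free monomer 2.6 M; initiator 30 mM; time 40 s

    free monomer + initiator → living end + monomer in chains (k1 = 0.205 L mol⁻¹ s⁻¹)
    free monomer + living end → monomer in chains + living end, rate k2*[living end]*[free monomer] (k2 = 9.04 L mol⁻¹ s⁻¹)
    initiator → spent initiator A (k3 = 0.0993 s⁻¹)
    initiator + monomer in chains → spent initiator B (k4 = 0.0321 L mol⁻¹ s⁻¹)

- the average divides the monomer in chains by the number of chains begun, living and dead together
- run time (Wednesday's): 40 s

- which of the two ends with the longer chains by the average number of monomer units in a chain (chains begun, living or dead) ("neither" if they lie within 10%) (Wednesday's / Thursday's / neither)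
- average number of monomer units in a chain (chains begun, living or dead) at the end, Wednesday's
- average number of monomer units in a chain (chains begun, living or dead) at the end, Thursday's

Write the balance of the initiator, the smaller charge. At the start it leaves in two ways: it begins a chain with free monomer, or it decays to spent initiator A. Monomer in chains is still absent, so the loss to spent initiator B has not begun. Take the two starting rates per initiator:

capture 0.533 s⁻¹, decay 0.0993 s⁻¹, total 0.632 s⁻¹

share = 84.3%

Call this the capture share, the part of the charged initiator that begins a chain while free monomer stands at its charge. It is the starting value of the initiator efficiency.

Wednesday's: chains 19.4 mM, length 134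

Thursday's: chains 25.3 mM, length 103

These lengths should come out low. Free monomer falls as chains grow, which lowers the capture share. With those chains begun, Wednesday's free monomer drains at about 0.175 s⁻¹, slower than the initiator leaves at the start, and Thursday's at about 0.229 s⁻¹, also slower. So the share should sag a little, and a little more on Thursday's.

These drains give free monomer a half-life of about 3.95 s on Wednesday's flask and 3.03 s on Thursday's, each shorter than the run. You can therefore put the charge on top of the fraction. The charges differ by 30.4%, wider than the margin. So charge 23 mM, as in Wednesday's flask.

The forecast names Wednesday's, at 141 against 111, holding that “chains begun equal the final living ends”.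

The simulation gives Wednesday's, with 141 for Wednesday's flask and 111 for Thursday's. Read back over the whole run, the part of the charged initiator that began chains is 79.8% on Wednesday's flask and 78.2% on Thursday's.

Now take Thursday's flask with 0.051 M of initiator. The starting share is unchanged, so chains should come to 43.0 mM and the first estimate of length to 60.5. The drain comes to about 0.389 s⁻¹, still slower than the starting 0.632 s⁻¹ but closer, so expect a larger sag. The simulation gives a length of 69.5, with 99.9% of the charged free monomer in chains, and the part of that flask's initiator that began chains, read back over the whole run, is 73.3%.

The constants stand for no real mixture, and the outcome is calculated.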